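**Remark (working locants and assumption).** Decalin carbons are C1–C10 and cyclopentane carbons C1′–C5′ as defined in the first section; these are working labels, not IUPAC locants. (1R,3S)-Camphoric acid 1 and the (R)-enedione 6 are taken as purchasable.

## The problem

1. Working locants: C1 is the carbinol carbon that carries the five-membered ring, then C2, C3, C4 (angular CH3), C5 (CHBr), C6, C7, C8 (CH3, OH), C9 (angular OH) and C10; the cyclopentane is C1′ (quaternary, CH3, bonded to C1), C2′ (CHOH), C3′ (CH2), C4′ (CHBr), C5′ (C(CH3)2).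
2. The skeleton is a trans-decalin joined through C1 to C1′, so that C5′–C1′–C1 are three contiguous fully substituted carbons; the C1′–C1 bond cannot be made by adding a C1′ nucleophile to a C1 ketone.
3. The five decalin stereocentres (1S,4R,5R,8S,9S) all refer to C4: the C4 methyl is axial, the C9 and C1 hydroxyls are axial on the opposite face, the C8 hydroxyl is axial and trans to the C9 hydroxyl, and the C5 bromine is equatorial and cis to the methyl.
4. The three cyclopentane centres (1′S,2′R,4′S) place C1, the C2′ hydroxyl and the C4′ bromine on one face; the two groups of centres meet only at the rotatable C1–C1′ bond, so absolute control has to come from two sources.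
5. Both bromides are secondary and neopentylic (C5 next to C4, C4′ next to C5′), so substitution at carbon is not a realistic way to make them.
6. The three tertiary alcohols are fragile: the C8/C9 trans-diaxial glycol can undergo pinacol shift, and the C1 alcohol becomes a retro-aldol site whenever C2′ is a ketone.
7. The feature that makes the key step possible is the array C1(OH)–C10H2–C9(OH)–C8(OH)CH3 shared by ring A (C1, C2, C3, C4, C9, C10) and ring B (C4–C9). The C8/C9 glycol is a hydrated C8=C9 olefin, and a C1 carbinol two bonds from that olefin is the product of an intramolecular carbonyl-ene reaction between a C1 ketone and an exocyclic C9=C10 methylene carrying a hydrogen on C8.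
8. Ring A can therefore be closed last, around an acyl carbon C1 that is already bonded to C1′, and the unit C5′(CH3)2–C1′(CH3)–C1(=O) is the C2–C1–CO2H unit of (1R,3S)-camphoric acid with the correct configuration at C1′.

## Retrosynthesis

**19 to 17.** The C4′–Br and C2′–H bonds are cut, leading back to cyclopentenone 17. Bromide then enters at an sp2 carbon by conjugate addition, which avoids substitution at a neopentyl centre. The forward step must place bromine cis to the C1 substituent; reversibility of the addition is relied on for that. The C2′ ketone must then be reduced from the methyl face, which a boron chelate with the C1 hydroxyl should enforce.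

**17 to 14.** The C2′ carbonyl oxygen is removed (allylic oxidation of cyclopentene 16 in the forward sense). The C8/C9 glycol is traced to epoxide 15 and this to the C8=C9 olefin of 14. Epoxidation anti to the axial C4 methyl, followed by trans-diaxial hydrolysis, is the standard way to the trans-diaxial glycol. It asks only for selectivity of the peracid between a tetrasubstituted and a hindered disubstituted olefin.

**14 to 13.** The C5–H and C6–H bonds are cut to give vinyl bromide 13. A radical hydrogenation of a haloalkene adds hydrogen, not bromine, to the hindered carbon, so the bromine can end equatorial next to the quaternary C4. The precursor carries the bromine on an sp2 carbon that is robust in all earlier steps.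

**13 to 12 (key cut).** The C1–C10 bond is cut and the C8=C9 olefin is moved back to C9=C10. This opens ring A and removes the C1 stereocentre, leaving a ketone 12 that contains only ring B and the cyclopentene. Cutting C1–C1′ instead would ask for the impossible nucleophile. Cutting C1–C2 in the ring-closing step would leave the C9 oxygen to be set separately. The forward reaction must attack a very hindered ketone, must give the axial C1 alcohol trans to the C4 methyl, and must deliver the olefin only toward C8.

**12 to 10 and 5.** The C1–C2 bond is cut between the acid chloride 5 (C1, C1′–C5′) and the α-carbon of acid 10 (C2–C10), whose carboxyl group serves as a traceless activator. A ketone synthesis by acylation and decarboxylation tolerates the vinyl bromide and both olefins.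

**5 to 1.** Acid chloride 5 comes from acid 4, and this from camphoric acid 1 by removing the secondary carboxyl group as CO2 with formation of the C3′=C4′ olefin (via redox-active ester 3). The tertiary carboxyl carbon of 1 is C1, and the quaternary stereocentre C1′ is bought.

**10 to 6.** Acid 10 is traced through 9 (C10 methylene removed), 8 (C8 methyl removed) and 7 to the (R)-enedione 6. The C9=C10 enone olefin of 6 is cleaved to reveal the C9 ketone, the C5 ketone becomes the vinyl bromide, and the C4 quaternary centre is bought. Two ring carbons of 6 are sacrificed; this is the price of keeping C1–C1′ out of any intermolecular bond formation.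

## Roads not taken

**Alternative 1:** the biomimetic cut of C5′–C1′ and the C1–O bond, which most chemists would draw first. The forward step is a bromonium-triggered cation–olefin cyclisation of a prenyl chain onto the tetrasubstituted C1′=C1 olefin of A1, with water capture at C1. It would make the C4′ bromide, C1′ and C1 in one operation. It was not chosen for three reasons: the bromine electrophile has no reason to prefer the trisubstituted over the tetrasubstituted olefin; attack at C1 (six-membered spiro closure) gives a tertiary cation just as attack at C1′ does, and related bisabolene-type systems close that way; and the acyclic allylic strain of the C2′ carbinol favours the wrong C1′/C2′ relation. The chosen plan buys C1′ and makes both bromides by addition to sp2 carbon with predictable geometry.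

**Alternative 2:** cut C1′–C1 between a decalone and a cyclopentane nucleophile. The forward step is a Mukaiyama aldol of the tetrasubstituted silyl enol ether A3 with the fully functionalised decalone A2 (or addition of a tertiary organometallic). The bond would join a quaternary carbon flanked by C(CH3)2 to a ketone carbon; the aldolate is prone to retro-aldol, and the facial selectivity at C1′ would rest on a remote bromine. In the chosen plan this bond is never formed.

**Alternative 3:** cut C5′–C1′ by a 1,2-shift. A 1-metallovinyl cyclobutanol adds to decalone A2 to give A4, and protonation of the methylene group triggers ring expansion of the 2,2-dimethylcyclobutanol to the cyclopentanone with migration of the C(CH3)2 carbon. The idea makes the congested bond by a shift that tolerates crowding. It fails on control: C1 is locally pseudo-symmetric (two CH2 neighbours) and cannot direct the face of the C1′ cation, so an enantiopure cyclobutanol and a tether would be needed; the tertiary allylic C–O bonds would ionise in competition; and the C4′ bromide would still have to be added afterwards.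

Key step: step 9

## Route

Step 1
Reactants: 1 (1R,3S)-camphoric acid
Product: 3 (1R,3S)-3-{[(1,3-dioxoisoindol-2-yl)oxy]carbonyl}-1,2,2-trimethylcyclopentane-1-carboxylic acid, via camphoric anhydride 2 (not isolated)
Conditions: N,N′-diisopropylcarbodiimide, CH2Cl2, rt; then N-hydroxyphthalimide, DMAP (cat.), rt
Reagents that add atoms: N-hydroxyphthalimide, ON1C(=O)c2ccccc2C1=O
Why: Carbodiimide dehydration closes the six-membered anhydride 2, and N-hydroxyphthalimide opens it at the secondary carbonyl because the tertiary one is shielded by the C1′ methyl and the gem-dimethyl group (regioselective acylation to a redox-active ester); no stereocentre is touched.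

Step 2
Reactants: 3 (1R,3S)-3-{[(1,3-dioxoisoindol-2-yl)oxy]carbonyl}-1,2,2-trimethylcyclopentane-1-carboxylic acid
Product: 4 (1R)-1,2,2-trimethylcyclopent-3-ene-1-carboxylic acid
Conditions: 5,10-dimethyl-5,10-dihydrophenazine (cat.), Cu(O2CCH(Et)Bu)2 (cat.), toluene, blue LED, rt
Reagents that add atoms: none
Why: Single-electron reduction of the N-acyloxyphthalimide releases CO2 and the secondary C4′ radical, which divalent copper oxidises with loss of a β-hydrogen (photoredox/copper decarboxylative olefination of a redox-active ester). C5′ is quaternary, so only the C3′=C4′ olefin can form, and C1′ is untouched.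

Step 3
Reactants: 4 (1R)-1,2,2-trimethylcyclopent-3-ene-1-carboxylic acid
Product: 5 (1R)-1,2,2-trimethylcyclopent-3-ene-1-carbonyl chloride
Conditions: (COCl)2, DMF (cat.), CH2Cl2, 0 °C to rt
Reagents that add atoms: oxalyl chloride, ClC(=O)C(=O)Cl
Why: Acid chloride formation through the chloroiminium species from oxalyl chloride and DMF; the acid has no α-hydrogen, so neither ketene formation nor epimerisation is possible.

Step 4
Reactants: 6 (8aR)-8a-methyl-3,4,8,8a-tetrahydronaphthalene-1,6(2H,7H)-dione
Product: 7 (4aR)-5-bromo-4a-methyl-4,4a,7,8-tetrahydronaphthalen-2(3H)-one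
Conditions: P(OPh)3, Br2, CH2Cl2, −60 °C; then 6, Et3N, −60 °C to reflux
Reagents that add atoms: bromine, BrBr
Why: The phosphite–bromine adduct converts an enolisable ketone into the vinyl bromide (ketone-to-vinyl-halide reaction). The saturated C5 ketone should react before the less electrophilic enone carbonyl and can enolise only toward C6 because C4 is quaternary.

Step 5
Reactants: 7 (4aR)-5-bromo-4a-methyl-4,4a,7,8-tetrahydronaphthalen-2(3H)-one
Product: 8 3-[(1R)-2-bromo-1-methyl-6-oxocyclohex-2-en-1-yl]propanoic acid
Conditions: O3 (1.0 equiv), CH2Cl2/MeOH, −78 °C; then H2O2, HCO2H, rt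
Reagents that add atoms: ozone, [O-][O+]=O; hydrogen peroxide, OO
Why: Ozonolysis of the enone olefin with oxidative work-up gives the C9 ketone and, after oxidative loss of the old olefinic CH from the α-keto aldehyde, a propanoic acid chain on C4 whose carboxyl carbon is removed again in step 8. The vinyl bromide is deactivated toward ozone by the halogen, and C4 is not touched.

Step 6
Reactants: 8 3-[(1R)-2-bromo-1-methyl-6-oxocyclohex-2-en-1-yl]propanoic acid
Product: 9 3-[(1R,5RS)-2-bromo-1,5-dimethyl-6-oxocyclohex-2-en-1-yl]propanoic acid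
Conditions: LiN(iPr)2 (2.2 equiv), THF, −78 to −30 °C; MeI (1.1 equiv); aq. HCl
Reagents that add atoms: iodomethane, CI
Why: The carboxylate/ketone-enolate dianion is methylated at C8, the only enolisable position of the C9 ketone because C4 is quaternary (enolate alkylation). The new centre forms as a mixture, which does not matter because C8 becomes sp2 in step 9.

Step 7
Reactants: 9 3-[(1R,5RS)-2-bromo-1,5-dimethyl-6-oxocyclohex-2-en-1-yl]propanoic acid
Product: 10 3-[(1R,5RS)-2-bromo-1,5-dimethyl-6-methylidenecyclohex-2-en-1-yl]propanoic acid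
Conditions: Ph3PCH3Br, KOtBu (excess), toluene, 80 °C; aq. HCl
Reagents that add atoms: methyltriphenylphosphonium bromide, C[P+](c1ccccc1)(c1ccccc1)c1ccccc1.[Br-]
Why: Wittig methylenation with the ylide from KOtBu works on hindered α-quaternary cyclohexanones at elevated temperature and installs C10; the vinyl bromide and the carboxylate are inert to the ylide.

Step 8
Reactants: 10 3-[(1R,5RS)-2-bromo-1,5-dimethyl-6-methylidenecyclohex-2-en-1-yl]propanoic acid; 5 (1R)-1,2,2-trimethylcyclopent-3-ene-1-carbonyl chloride
Product: 12 3-[(1R,5RS)-2-bromo-1,5-dimethyl-6-methylidenecyclohex-2-en-1-yl]-1-[(1R)-1,2,2-trimethylcyclopent-3-en-1-yl]propan-1-one, via β-keto acid 11 (not isolated)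
Conditions: 10, LiN(iPr)2 (2.2 equiv), THF/DMPU, −78 to 0 °C; 5 (0.5 equiv), −78 °C to rt; aq. HCl, then 50 °C
Reagents that add atoms: none
Why: The α-carbanion of the carboxylate dianion is acylated on carbon by the non-enolisable acid chloride, and β-keto acid 11 loses CO2 on mild heating (dianion acylation/decarboxylation ketone synthesis). This forms the C1–C2 bond; the tertiary acyl group cannot form a ketene, and the hindered ketone does not add a second nucleophile.

Step 9
Reactants: 12 3-[(1R,5RS)-2-bromo-1,5-dimethyl-6-methylidenecyclohex-2-en-1-yl]-1-[(1R)-1,2,2-trimethylcyclopent-3-en-1-yl]propan-1-one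
Product: 13 (2S,4aR)-5-bromo-4a,8-dimethyl-2-[(1R)-1,2,2-trimethylcyclopent-3-en-1-yl]-1,2,3,4,4a,7-hexahydronaphthalen-2-ol
Conditions: Me2AlCl (2 equiv), CH2Cl2, −78 to 0 °C
Reagents that add atoms: none
Why: Me2AlCl binds the C1 ketone, the terminal carbon C10 of the exocyclic C9=C10 olefin attacks it, and the allylic hydrogen on C8 passes to oxygen: a Lewis-acid-promoted type-two intramolecular carbonyl-ene reaction, whose closest precedent is the cyclisation of 6-methylhept-6-en-2-one-type ketones to 3-methylidenecyclohexanols. Ring A closes as a six-membered ring in which the carbonyl is attacked exo (oxygen outside the ring) by an olefin lying inside the new ring, and the double bond moves to C8=C9, the only position open to it because C4 has no hydrogen. In the bicyclic transition state the oxygen has to sit axial on the new ring to reach the C8 hydrogen, which puts the very large cyclopentenyl group equatorial, so C1 is formed with an axial hydroxyl. The C4 methyl is axial to the forming ring because C5 lies near the plane of the sp2 centre C9, and axial positions at C1 and C4 are anti, so the C1 hydroxyl ends trans to the C4 methyl as in 19 (C1 S). Both C8 epimers of 12 converge on 13 because C8 becomes sp2; an epimer whose hydrogen is badly aligned can react through the open C9 cation and lose the same proton. Selectivity is needed against chloride capture of that cation and against the other two olefins: Me2AlCl scavenges protons and has a poorly nucleophilic counter-ion, the vinyl bromide is deactivated, and the cyclopentene cannot reach C1 through a ring of reasonable size. C1′ is not touched; the C1′/C1 relation is fixed by the ring geometry, against the acyclic 1,2-induction from C1′, which is the main reason the step may be slow.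

Step 10
Reactants: 13 (2S,4aR)-5-bromo-4a,8-dimethyl-2-[(1R)-1,2,2-trimethylcyclopent-3-en-1-yl]-1,2,3,4,4a,7-hexahydronaphthalen-2-ol
Product: 14 (2S,4aR,5R)-5-bromo-4a,8-dimethyl-2-[(1R)-1,2,2-trimethylcyclopent-3-en-1-yl]-1,2,3,4,4a,5,6,7-octahydronaphthalen-2-ol
Conditions: Mn(dpm)3 (dpm = 2,2,6,6-tetramethylheptane-3,5-dionate, cat.), PhSiH3, tBuOOH, iPrOH, rt
Reagents that add atoms: none
Why: Hydrogen-atom transfer from the manganese hydride to C6 gives the bromine-stabilised C5 radical, which should take its second hydrogen from the face anti to the axial C4 methyl, so bromine ends equatorial and cis to the methyl (radical hydrogenation of a haloalkene, no C–Br hydrogenolysis). The tetrasubstituted C8=C9 olefin and the 1,2-disubstituted cyclopentene should react much more slowly with the bulky metal hydride.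

Step 11
Reactants: 14 (2S,4aR,5R)-5-bromo-4a,8-dimethyl-2-[(1R)-1,2,2-trimethylcyclopent-3-en-1-yl]-1,2,3,4,4a,5,6,7-octahydronaphthalen-2-ol
Product: 15 (1S,4R,5R,8R,9S)-5-bromo-8,9-epoxy-4,8-dimethyl-1-[(1R)-1,2,2-trimethylcyclopent-3-en-1-yl]decalin-1-ol (working locants; epoxide oxygen syn to the C1 hydroxyl)
Conditions: mCPBA (1.05 equiv), NaHCO3, CH2Cl2, −20 °C
Reagents that add atoms: 3-chloroperoxybenzoic acid, OOC(=O)c1cccc(Cl)c1
Why: Peracid epoxidation is fastest at the tetrasubstituted C8=C9 olefin and occurs anti to the axial C4 methyl, the same face to which the axial homoallylic C1 hydroxyl directs by hydrogen bonding (Prilezhaev epoxidation); the hindered disubstituted cyclopentene is left.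

Step 12
Reactants: 15 (1S,4R,5R,8R,9S)-5-bromo-8,9-epoxy-4,8-dimethyl-1-[(1R)-1,2,2-trimethylcyclopent-3-en-1-yl]decalin-1-ol
Product: 16 (1S,4R,4aR,7S,8aS)-4-bromo-1,4a-dimethyl-7-[(1R)-1,2,2-trimethylcyclopent-3-en-1-yl]decahydronaphthalene-1,7,8a-triol
Conditions: HClO4 (cat.), THF/H2O, 0 °C
Reagents that add atoms: water, O
Why: Acid-catalysed trans-diaxial opening of the epoxide: water attacks C8, the less hindered tertiary carbon, from the face of the C4 methyl, so the C8 hydroxyl is axial and C9 keeps its axial oxygen, giving the (8S,9S) glycol of 19.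

Step 13
Reactants: 16 (1S,4R,4aR,7S,8aS)-4-bromo-1,4a-dimethyl-7-[(1R)-1,2,2-trimethylcyclopent-3-en-1-yl]decahydronaphthalene-1,7,8a-triol
Product: 17 (5R)-5-[(2S,4aR,5R,8S,8aS)-5-bromo-2,8,8a-trihydroxy-4a,8-dimethyldecahydronaphthalen-2-yl]-4,4,5-trimethylcyclopent-2-en-1-one
Conditions: Rh2(cap)4 (cap = caprolactamate, cat.), tBuOOH (aq.), CH2Cl2, rt
Reagents that add atoms: tert-butyl hydroperoxide, CC(C)(C)OO
Why: The dirhodium caprolactamate/tBuOOH allylic oxidation abstracts an allylic hydrogen by a tert-butylperoxy radical; C2′ is the only allylic CH2 of the only remaining olefin (C5′ is quaternary), so the enone forms regiospecifically. Tertiary alcohols and alkyl bromides are inert, and base is left out to avoid retro-aldol cleavage of C1–C1′.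

Step 14
Reactants: 17 (5R)-5-[(2S,4aR,5R,8S,8aS)-5-bromo-2,8,8a-trihydroxy-4a,8-dimethyldecahydronaphthalen-2-yl]-4,4,5-trimethylcyclopent-2-en-1-one
Product: 19 (1S,4R,4aR,7S,8aS)-4-bromo-7-[(1S,2R,4S)-4-bromo-2-hydroxy-1,5,5-trimethylcyclopentyl]-1,4a-dimethyldecahydronaphthalene-1,7,8a-triol, via β-bromo ketone 18 (not isolated)
Conditions: HBr (1.2 equiv), CH2Cl2, −40 to −10 °C; then THF/MeOH, Et2BOMe, NaBH4, −78 °C; MeOH co-evaporation
Reagents that add atoms: hydrogen bromide, Br
Why: HBr adds reversibly to the protonated cyclopentenone (conjugate hydrobromination), so C4′ should equilibrate to the isomer with bromine pseudo-equatorial and cis to the bulky pseudo-equatorial C1 substituent on C1′; this is the (4′S) centre of 19, made without substitution at a neopentyl carbon, and the tertiary alcohols are shielded from ionisation at low temperature by their β-oxygen substituents. The diethylboron chelate between the C1 hydroxyl and the C2′ ketone then holds the decalin unit on one face of the five-membered ring, and NaBH4 delivers hydride from the open methyl face (Narasaka–Prasad reduction), giving the C2′ alcohol cis to C1 (2′R).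

## Compound list

1 | (1R,3S)-camphoric acid [(1R,3S)-1,2,2-trimethylcyclopentane-1,3-dicarboxylic acid] | OC(=O)[C@]1(C)CC[C@H](C(=O)O)C1(C)C | starting material
2 | camphoric anhydride [(1R,5S)-1,8,8-trimethyl-3-oxabicyclo[3.2.1]octane-2,4-dione] | O=C1OC(=O)[C@]2(C)CC[C@H]1C2(C)C | intermediate
3 | (1R,3S)-3-{[(1,3-dioxoisoindol-2-yl)oxy]carbonyl}-1,2,2-trimethylcyclopentane-1-carboxylic acid | OC(=O)[C@]1(C)CC[C@H](C(=O)ON2C(=O)c3ccccc3C2=O)C1(C)C | intermediate
4 | (1R)-1,2,2-trimethylcyclopent-3-ene-1-carboxylic acid | OC(=O)[C@]1(C)CC=CC1(C)C | intermediate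
5 | (1R)-1,2,2-trimethylcyclopent-3-ene-1-carbonyl chloride | ClC(=O)[C@]1(C)CC=CC1(C)C | intermediate
6 | (8aR)-8a-methyl-3,4,8,8a-tetrahydronaphthalene-1,6(2H,7H)-dione | O=C1CC[C@@]2(C)C(=O)CCCC2=C1 | starting material
7 | (4aR)-5-bromo-4a-methyl-4,4a,7,8-tetrahydronaphthalen-2(3H)-one | O=C1CC[C@@]2(C)C(Br)=CCCC2=C1 | intermediate
8 | 3-[(1R)-2-bromo-1-methyl-6-oxocyclohex-2-en-1-yl]propanoic acid | OC(=O)CC[C@@]1(C)C(Br)=CCCC1=O | intermediate
9 | 3-[(1R,5RS)-2-bromo-1,5-dimethyl-6-oxocyclohex-2-en-1-yl]propanoic acid (both C5 epimers) | OC(=O)CC[C@@]1(C)C(Br)=CCC(C)C1=O | intermediate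
10 | 3-[(1R,5RS)-2-bromo-1,5-dimethyl-6-methylidenecyclohex-2-en-1-yl]propanoic acid (both C5 epimers) | OC(=O)CC[C@@]1(C)C(Br)=CCC(C)C1=C | intermediate
11 | 2-{[(1R,5RS)-2-bromo-1,5-dimethyl-6-methylidenecyclohex-2-en-1-yl]methyl}-3-oxo-3-[(1R)-1,2,2-trimethylcyclopent-3-en-1-yl]propanoic acid | OC(=O)C(C[C@@]1(C)C(Br)=CCC(C)C1=C)C(=O)[C@]1(C)CC=CC1(C)C | intermediate
12 | 3-[(1R,5RS)-2-bromo-1,5-dimethyl-6-methylidenecyclohex-2-en-1-yl]-1-[(1R)-1,2,2-trimethylcyclopent-3-en-1-yl]propan-1-one | O=C(CC[C@@]1(C)C(Br)=CCC(C)C1=C)[C@]1(C)CC=CC1(C)C | intermediate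
13 | (2S,4aR)-5-bromo-4a,8-dimethyl-2-[(1R)-1,2,2-trimethylcyclopent-3-en-1-yl]-1,2,3,4,4a,7-hexahydronaphthalen-2-ol | CC1(C)C=CC[C@@]1(C)[C@]1(O)CC[C@@]2(C)C(Br)=CCC(C)=C2C1 | intermediate
14 | (2S,4aR,5R)-5-bromo-4a,8-dimethyl-2-[(1R)-1,2,2-trimethylcyclopent-3-en-1-yl]-1,2,3,4,4a,5,6,7-octahydronaphthalen-2-ol | CC1(C)C=CC[C@@]1(C)[C@]1(O)CC[C@@]2(C)[C@H](Br)CCC(C)=C2C1 | intermediate
15 | (1S,4R,5R,8R,9S)-5-bromo-8,9-epoxy-4,8-dimethyl-1-[(1R)-1,2,2-trimethylcyclopent-3-en-1-yl]decalin-1-ol (working locants) | CC1(C)C=CC[C@@]1(C)[C@]1(O)CC[C@@]2(C)[C@H](Br)CC[C@@]3(C)O[C@@]23C1 | intermediate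
16 | (1S,4R,4aR,7S,8aS)-4-bromo-1,4a-dimethyl-7-[(1R)-1,2,2-trimethylcyclopent-3-en-1-yl]decahydronaphthalene-1,7,8a-triol | CC1(C)C=CC[C@@]1(C)[C@]1(O)CC[C@@]2(C)[C@H](Br)CC[C@](C)(O)[C@]2(O)C1 | intermediate
17 | (5R)-5-[(2S,4aR,5R,8S,8aS)-5-bromo-2,8,8a-trihydroxy-4a,8-dimethyldecahydronaphthalen-2-yl]-4,4,5-trimethylcyclopent-2-en-1-one | CC1(C)C=CC(=O)[C@@]1(C)[C@]1(O)CC[C@@]2(C)[C@H](Br)CC[C@](C)(O)[C@]2(O)C1 | intermediate
18 | (2R,4S)-4-bromo-2-[(2S,4aR,5R,8S,8aS)-5-bromo-2,8,8a-trihydroxy-4a,8-dimethyldecahydronaphthalen-2-yl]-2,3,3-trimethylcyclopentan-1-one | CC1(C)[C@@H](Br)CC(=O)[C@@]1(C)[C@]1(O)CC[C@@]2(C)[C@H](Br)CC[C@](C)(O)[C@]2(O)C1 | intermediate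
19 | (1S,4R,4aR,7S,8aS)-4-bromo-7-[(1S,2R,4S)-4-bromo-2-hydroxy-1,5,5-trimethylcyclopentyl]-1,4a-dimethyldecahydronaphthalene-1,7,8a-triol | CC1(C)[C@@H](Br)C[C@@H](O)[C@@]1(C)[C@]1(O)CC[C@@]2(C)[C@H](Br)CC[C@](C)(O)[C@]2(O)C1 | target

## Step count and least certain steps

Total: 14 steps. Longest linear sequence: 11 steps (6 to 19, steps 4–14); the camphoric acid branch joins at step 8 after 3 steps.

**Step 9 (key step).** The likeliest failure is that the ketone, flanked by the quaternary C1′ and working against the acyclic 1,2-induction from C1′, does not react before the Lewis acid isomerises the exocyclic olefin; the other is that the open C9 cation is captured or loses a C10 proton. Fallback: from 12, SnCl4 at −78 °C is used for a stepwise Prins closure with chloride capture at C9, giving the chloro alcohol F1; its tertiary chloride is then eliminated toward C8 with AgOTf and 2,6-lutidine, returning to the route at 13.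

**Step 14.** Ionisation of a tertiary alcohol or acid-catalysed retro-aldol cleavage of C1–C1′ may compete with the conjugate addition, and the equilibrium at C4′ may not be reached before the bromo ketone loses HBr again. Fallback: from 17, copper-catalysed conjugate borylation (CuCl, NaOtBu (cat.), a bisphosphine, B2pin2, MeOH) should give the β-boryl ketone F2 with boron anti to the decalin unit. Narasaka–Prasad reduction gives the boryl alcohol F3, and TMSOTf/2,6-lutidine gives the tetrakis(trimethylsilyl) ether F4. Addition of 3,5-bis(trifluoromethyl)phenyllithium and then N-bromosuccinimide brominates the boronate with inversion to the silylated dibromide F5, and HCl in MeOH returns to the route at 19.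

**Step 10.** Hydrogen-atom transfer may also reach the C8=C9 olefin, or the C5 radical may take hydrogen from the wrong face; either would erode the alkene needed in step 11 or the C5 configuration. Fallback: from 13, concerted syn transfer of H2 from diimide (2-nitrobenzenesulfonylhydrazide, Et3N) to the face anti to the C4 methyl; this leaves tetrasubstituted olefins alone and returns to the route at 14 with no new compound (F0).

**Step 5.** Ozone may not distinguish well enough between the enone olefin and the vinyl bromide, which would lead to over-cleavage. Fallback: from 7, nucleophilic epoxidation (H2O2, NaOH, MeOH), which only the enone can undergo, gives the epoxy ketone F6; periodic acid (H5IO6, aqueous THF) cleaves it, returning to the route at 8.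

**Step 8.** Generating the carboxylate dianion needs temperatures at which LiN(iPr)2 may attack the vinyl bromide, and proton transfer from the product limits conversion. Fallback: from 10, esterification with trimethylsilyldiazomethane gives the methyl ester F7; its lithium enolate (LiN(iPr)2, −78 °C) is acylated by 5 to the β-keto ester F8; Krapcho dealkoxycarbonylation (LiCl, wet DMSO, heat) returns to the route at 12.

## Further compounds

F1 | step 9 | (1S,4R)-5-bromo-9-chloro-4,8-dimethyl-1-[(1R)-1,2,2-trimethylcyclopent-3-en-1-yl]decal-5-en-1-ol (working locants; C8 and C9 as formed) | CC1(C)C=CC[C@@]1(C)[C@]1(O)CC[C@@]2(C)C(Br)=CCC(C)C2(Cl)C1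
F2 | step 14 | (2R,4R)-2-[(2S,4aR,5R,8S,8aS)-5-bromo-2,8,8a-trihydroxy-4a,8-dimethyldecahydronaphthalen-2-yl]-2,3,3-trimethyl-4-(4,4,5,5-tetramethyl-1,3,2-dioxaborolan-2-yl)cyclopentan-1-one (boron trans to the decalin unit) | CC1(C)[C@H](B2OC(C)(C)C(C)(C)O2)CC(=O)[C@@]1(C)[C@]1(O)CC[C@@]2(C)[C@H](Br)CC[C@](C)(O)[C@]2(O)C1
F3 | step 14 | C2′ alcohol of F2 (hydroxyl cis to the decalin unit, boron trans) | CC1(C)[C@H](B2OC(C)(C)C(C)(C)O2)C[C@@H](O)[C@@]1(C)[C@]1(O)CC[C@@]2(C)[C@H](Br)CC[C@](C)(O)[C@]2(O)C1
F4 | step 14 | tetrakis(trimethylsilyl) ether of F3 | CC1(C)[C@H](B2OC(C)(C)C(C)(C)O2)C[C@@H](O[Si](C)(C)C)[C@@]1(C)[C@]1(O[Si](C)(C)C)CC[C@@]2(C)[C@H](Br)CC[C@](C)(O[Si](C)(C)C)[C@]2(O[Si](C)(C)C)C1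
F5 | step 14 | tetrakis(trimethylsilyl) ether of 19 | CC1(C)[C@@H](Br)C[C@@H](O[Si](C)(C)C)[C@@]1(C)[C@]1(O[Si](C)(C)C)CC[C@@]2(C)[C@H](Br)CC[C@](C)(O[Si](C)(C)C)[C@]2(O[Si](C)(C)C)C1
F0 | step 10 | none | none
F6 | step 5 | (4aR)-5-bromo-1,8a-epoxy-4a-methyl-octahydronaphthalen-2-one-type epoxy ketone of 7 (epoxide on the former enone olefin, both faces) | O=C1CC[C@@]2(C)C(Br)=CCCC23OC13
F7 | step 8 | methyl 3-[(1R,5RS)-2-bromo-1,5-dimethyl-6-methylidenecyclohex-2-en-1-yl]propanoate | COC(=O)CC[C@@]1(C)C(Br)=CCC(C)C1=C
F8 | step 8 | methyl 2-{[(1R,5RS)-2-bromo-1,5-dimethyl-6-methylidenecyclohex-2-en-1-yl]methyl}-3-oxo-3-[(1R)-1,2,2-trimethylcyclopent-3-en-1-yl]propanoate | COC(=O)C(C[C@@]1(C)C(Br)=CCC(C)C1=C)C(=O)[C@]1(C)CC=CC1(C)C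
A1 | alternative 1 | (4R,5R,8S,9S)-5-bromo-1-[(3R)-3-hydroxy-6-methylhept-5-en-2-ylidene]-4,8-dimethyldecalin-8,9-diol (working locants; olefin geometry open) | CC(C)=CC[C@@H](O)C(C)=C1CC[C@@]2(C)[C@H](Br)CC[C@](C)(O)[C@]2(O)C1
A2 | alternative 2 | (4R,5R,8S,9S)-5-bromo-8,9-dihydroxy-4,8-dimethyldecalin-1-one (working locants) | O=C1CC[C@@]2(C)[C@H](Br)CC[C@](C)(O)[C@]2(O)C1
A3 | alternative 2 | (4S)-4-bromo-2,3,3-trimethyl-1-(trimethylsilyloxy)cyclopent-1-ene | CC1=C(O[Si](C)(C)C)C[C@H](Br)C1(C)C
A4 | alternative 3 | 1-{1-[(1S,4R,5R,8S,9S)-5-bromo-1,8,9-trihydroxy-4,8-dimethyldecalin-1-yl]ethenyl}-2,2-dimethylcyclobutan-1-ol (working locants; cyclobutanol centre open) | C=C(C1(O)CCC1(C)C)[C@]1(O)CC[C@@]2(C)[C@H](Br)CC[C@](C)(O)[C@]2(O)C1
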